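**Plan**
1. Numbering: chain C1–C8 (C1H2=C2, carbinol C3, C6=C7, C8H2–O), arene C1'–C6' (ether oxygen on C1'), side chain C1''–C3''. The cuts are C4'–C1'' (Suzuki–Miyaura), then C7–C8 together with C6–CH3 (methylalumination and aryloxymethylation of a C6≡C7H alkyne), then C2–C3 (isopropenyl Grignard on a Weinreb amide). The O–C8 bond is made on the phenol before C8 meets the chain.
2. Enabling feature: in C5H2–C6(CH3)=C7H–C8H2–OAr the C6 methyl and C8 sit cis on the E-trisubstituted alkene. This is the pattern left when CH3 and a metal add to the same face of a terminal alkyne and the metal is then replaced by a one-carbon electrophile. The benzene ring is bought and no ring is formed.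
3. Forward: pentynoic acid → Weinreb amide → enynone → (R)-enynol → silyl ether (4 steps). Bromosyringol → methylthiomethyl ether → chloromethyl ether (2 steps). The two parts are joined in step 7, followed by Suzuki coupling and global desilylation.
4. Stereochemistry: C3 (R) comes from a CBS reduction with the (S)-oxazaborolidine, 6E from syn carbometalation and retentive capture, and 1''E from the E-alkenylboronate.

Key step: step 7

Remark: the target SMILES is read as 3R, 6E, 1''E; salts formed by mere proton transfer (phenoxide, alkoxides, partly metalated alkyne) and the borate ester hydrolysed at the work-up of step 3 are treated as forms of the numbered compounds.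

**Step 1**
Reactants: 1 pent-4-ynoic acid; 2 N,O-dimethylhydroxylamine hydrochloride
Product: 4 N-methoxy-N-methylpent-4-ynamide, via pent-4-ynoyl imidazolide 3 (not isolated)
Conditions: 1,1'-carbonyldiimidazole (1.1 equiv), CH2Cl2, 0 °C → rt; then 2 (1.2 equiv), rt
Reagents that add atoms: N,O-dimethylhydroxylamine hydrochloride (2), CNOC.Cl; 1,1'-carbonyldiimidazole, O=C(n1ccnc1)n1ccnc1 (imidazolyl group of 3 only)
Why: Weinreb amide formation by carbonyldiimidazole activation, in which the acid becomes acylimidazole 3 with loss of CO2 and the amine, freed by the released imidazole, displaces the imidazolyl group while the terminal alkyne stays inert.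

**Step 2**
Reactants: 4 N-methoxy-N-methylpent-4-ynamide; 5 isopropenylmagnesium bromide
Product: 7 2-methylhept-1-en-6-yn-3-one, via magnesium chelate 6 (not isolated)
Conditions: 5 (2.3 equiv), THF, −78 → 0 °C; inverse quench into cold 1 M HCl
Reagents that add atoms: isopropenylmagnesium bromide (5), C=C(C)[Mg]Br
Why: Weinreb ketone synthesis, in which addition stops at the five-membered N,O-chelate 6 until the quench, the extra reagent covers the acidic alkyne C–H, and the cold acidic inverse quench keeps the released amine protonated so that it cannot add to the enone.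

**Step 3**
Reactants: 7 2-methylhept-1-en-6-yn-3-one
Product: 8 (R)-2-methylhept-1-en-6-yn-3-ol
Conditions: (3aS)-1-methyl-3,3-diphenyltetrahydro-1H,3H-pyrrolo[1,2-c][1,3,2]oxazaborole [(S)-Me-CBS, C18H20BNO] (0.2 equiv), catecholborane (1.8 equiv), toluene, −78 °C; aqueous NaOH work-up
Reagents that add atoms: none
Why: Corey–Bakshi–Shibata reduction, in which the carbonyl oxygen binds the ring boron through the lone pair on the side of the slimmer CH2CH2C≡CH arm, the branched sp2 isopropenyl group acts as the large substituent, and N-bound catecholborane passes hydride to the Si face through a six-membered transition state (the sense by which this catalyst turns acetophenone into (R)-1-phenylethanol), so C3 should be set as R, while catecholborane at −78 °C reduces 1,2 and leaves alkyne and alkene alone.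

**Step 4**
Reactants: 8 (R)-2-methylhept-1-en-6-yn-3-ol
Product: 9 tert-butyldimethyl{[(3R)-2-methylhept-1-en-6-yn-3-yl]oxy}silane
Conditions: TBSCl (1.3 equiv), imidazole (2.5 equiv), DMF, 0 °C → rt
Reagents that add atoms: tert-butyldimethylsilyl chloride, CC(C)(C)[Si](C)(C)Cl
Why: Standard imidazole-promoted O-silylation that breaks no bond at C3, giving an ether that tolerates Me3Al/Cp2ZrCl2, the alanate and aqueous phosphate and falls together with the primary silyl ether at the end.

**Step 5**
Reactants: 10 4-bromo-2,6-dimethoxyphenol; 11 chloromethyl methyl sulfide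
Product: 12 5-bromo-1,3-dimethoxy-2-[(methylsulfanyl)methoxy]benzene
Conditions: NaH (1.2 equiv), DMF, 0 °C; 11 (1.2 equiv), NaI (0.1 equiv), 0 °C → rt
Reagents that add atoms: chloromethyl methyl sulfide (11), CSCCl
Why: Williamson-type O-alkylation of the sodium phenoxide with the reactive α-chloro sulfide under iodide catalysis, the usual entry to aryl methylthiomethyl ethers and one that also serves 2,6-disubstituted phenols.

**Step 6**
Reactants: 12 5-bromo-1,3-dimethoxy-2-[(methylsulfanyl)methoxy]benzene
Product: 13 5-bromo-2-(chloromethoxy)-1,3-dimethoxybenzene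
Conditions: SO2Cl2 (1.0 equiv), CH2Cl2, −78 → 0 °C; volatiles removed in vacuo, crude 13 used at once
Reagents that add atoms: sulfuryl chloride, O=S(=O)(Cl)Cl
Why: Chlorinolysis of an O,S-acetal, in which sulfur is chlorinated far faster than the ring and the chlorosulfonium salt collapses to the aryl chloromethyl ether, an established conversion of aryl methylthiomethyl ethers whose co-products are all volatile, so no chromatography of the moisture-sensitive chloride is needed.

**Step 7**
Reactants: 9 tert-butyldimethyl{[(3R)-2-methylhept-1-en-6-yn-3-yl]oxy}silane; 14 trimethylaluminium; 13 5-bromo-2-(chloromethoxy)-1,3-dimethoxybenzene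
Product: 17 tert-butyl{[(3R,6E)-8-(4-bromo-2,6-dimethoxyphenoxy)-2,6-dimethylocta-1,6-dien-3-yl]oxy}dimethylsilane, via alkenyldimethylalane 15 (not isolated), via lithium alkenylalanate 16 (not isolated)
Conditions: 14 (2.0 equiv), Cp2ZrCl2 (0.2 equiv), CH2Cl2, 0 °C → rt; solvent and excess 14 removed in vacuo, hexane, filtration under argon; n-BuLi (0.95 equiv), hexane–THF, −78 → 0 °C; 13 (1.3 equiv), THF, −78 → 0 °C; aq. potassium sodium tartrate
Reagents that add atoms: trimethylaluminium (14), C[Al](C)C; 5-bromo-2-(chloromethoxy)-1,3-dimethoxybenzene (13), COc1cc(Br)cc(OC)c1OCCl; n-butyllithium, [Li]CCCC (butyl group and lithium of 16 only)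
Why: Proposed new method: the methylzirconocene–aluminium pair formed from Cp2ZrCl2 and 14 adds Me–Zr syn across the terminal alkyne of 9 through a four-centre transition state, methyl going to the internal carbon C6 and the metal to the terminal carbon C7, and Zr-to-Al exchange gives alane 15 with the new methyl cis to aluminium. Butyllithium converts 15 into the tetracoordinate alanate 16, whose alkenyl–Al σ bond displaces chloride from the oxygen-activated CH2 of 13 (SN2 with oxocarbenium character, Li+ taking up chloride) with retention at the sp2 carbon, so C8 ends up cis to the C6 methyl and the alkene is E. The closest known reaction type is the Negishi methylalumination of terminal alkynes followed by capture of the 2-methylalkenylalane or its lithium alanate with chloromethyl methyl ether, formaldehyde or chloroformates, and what has not been shown is an aryl chloromethyl ether as the electrophile. No ring closes and no stereocentre is created, since C3 is a spectator three carbons from the alkyne and keeps its R configuration. The step needs alkyne-over-alkene chemoselectivity (the 1,1-disubstituted C1=C2 alkene and the bulky silyl ether do not engage Me3Al/Cp2ZrCl2), alkenyl-over-alkyl transfer from aluminium (sp2 ligands leave mixed alanates first) and an untouched C–Br bond (substoichiometric butyllithium is fully bound to aluminium and no late transition metal is present). The ate complex is preferred to the neutral alane because it leaves no Me2AlCl behind, which could ionise 13 towards Friedel–Crafts self-alkylation or cleave the acid-labile allyl aryl ether of 17, and stripping excess 14 beforehand keeps methyl transfer to 13 small.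

**Step 8**
Reactants: 17 tert-butyl{[(3R,6E)-8-(4-bromo-2,6-dimethoxyphenoxy)-2,6-dimethylocta-1,6-dien-3-yl]oxy}dimethylsilane; 18 (E)-3-(tert-butyldimethylsilyloxy)prop-1-enylboronic acid pinacol ester
Product: 19 tert-butyl{[(2E)-3-(4-{[(2E,6R)-6-[(tert-butyldimethylsilyl)oxy]-3,7-dimethylocta-2,7-dien-1-yl]oxy}-3,5-dimethoxyphenyl)prop-2-en-1-yl]oxy}dimethylsilane
Conditions: 18 (1.3 equiv), Pd(OAc)2 (5 mol %), 2-dicyclohexylphosphino-2',6'-dimethoxybiphenyl (SPhos, 10 mol %), K3PO4 (3 equiv), THF–H2O 10:1, 45 °C
Reagents that add atoms: (E)-3-(tert-butyldimethylsilyloxy)prop-1-enylboronic acid pinacol ester (18), CC(C)(C)[Si](C)(C)OC/C=C/B1OC(C)(C)C(C)(C)O1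
Why: Suzuki–Miyaura coupling that transfers the alkenyl group with retention of its E geometry, the electron-rich bulky biarylphosphine letting zerovalent palladium insert into the electron-rich C–Br bond at mild temperature faster than it can ionise the hindered trisubstituted allyl aryl ether, while both silyl ethers tolerate aqueous phosphate.

**Step 9**
Reactants: 19 bis-silyl ether
Product: 20 (3R,6E)-8-{4-[(1E)-3-hydroxyprop-1-en-1-yl]-2,6-dimethoxyphenoxy}-2,6-dimethylocta-1,6-dien-3-ol (target)
Conditions: Bu4NF (3 equiv), THF, 0 °C → rt
Reagents that add atoms: none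
Why: Fluoride-induced desilylation cleaves only the two Si–O bonds, so the C3–O bond, its R configuration, both E alkenes and the allyl aryl ether should remain unchanged.

**Compound list**
1 | pent-4-ynoic acid | C#CCCC(=O)O | starting material
2 | N,O-dimethylhydroxylamine hydrochloride | CNOC.Cl | starting material
3 | 1-(1H-imidazol-1-yl)pent-4-yn-1-one | C#CCCC(=O)n1ccnc1 | intermediate
4 | N-methoxy-N-methylpent-4-ynamide | C#CCCC(=O)N(C)OC | intermediate
5 | isopropenylmagnesium bromide | C=C(C)[Mg]Br | starting material
6 | bromomagnesium 3-[methoxy(methyl)amino]-2-methylhept-1-en-6-yn-3-olate (tetrahedral chelate) | C#CCCC(O[Mg]Br)(N(C)OC)C(C)=C | intermediate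
7 | 2-methylhept-1-en-6-yn-3-one | C=C(C)C(=O)CCC#C | intermediate
8 | (R)-2-methylhept-1-en-6-yn-3-ol | C=C(C)[C@H](O)CCC#C | intermediate
9 | tert-butyldimethyl{[(3R)-2-methylhept-1-en-6-yn-3-yl]oxy}silane | C=C(C)[C@H](O[Si](C)(C)C(C)(C)C)CCC#C | intermediate
10 | 4-bromo-2,6-dimethoxyphenol | COc1cc(Br)cc(OC)c1O | starting material
11 | chloromethyl methyl sulfide | CSCCl | starting material
12 | 5-bromo-1,3-dimethoxy-2-[(methylsulfanyl)methoxy]benzene | COc1cc(Br)cc(OC)c1OCSC | intermediate
13 | 5-bromo-2-(chloromethoxy)-1,3-dimethoxybenzene | COc1cc(Br)cc(OC)c1OCCl | intermediate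
14 | trimethylaluminium | C[Al](C)C | starting material
15 | {(1E,5R)-5-[(tert-butyldimethylsilyl)oxy]-2,6-dimethylhepta-1,6-dien-1-yl}dimethylalane | C=C(C)[C@H](O[Si](C)(C)C(C)(C)C)CC/C(C)=C/[Al](C)C | intermediate
16 | lithium butyl{(1E,5R)-5-[(tert-butyldimethylsilyl)oxy]-2,6-dimethylhepta-1,6-dien-1-yl}dimethylalanate | C=C(C)[C@H](O[Si](C)(C)C(C)(C)C)CC/C(C)=C/[Al-](C)(C)CCCC.[Li+] | intermediate
17 | tert-butyl{[(3R,6E)-8-(4-bromo-2,6-dimethoxyphenoxy)-2,6-dimethylocta-1,6-dien-3-yl]oxy}dimethylsilane | C=C(C)[C@H](O[Si](C)(C)C(C)(C)C)CC/C(C)=C/COc1c(OC)cc(Br)cc1OC | intermediate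
18 | (E)-3-(tert-butyldimethylsilyloxy)prop-1-enylboronic acid pinacol ester | CC(C)(C)[Si](C)(C)OC/C=C/B1OC(C)(C)C(C)(C)O1 | starting material
19 | tert-butyl{[(2E)-3-(4-{[(2E,6R)-6-[(tert-butyldimethylsilyl)oxy]-3,7-dimethylocta-2,7-dien-1-yl]oxy}-3,5-dimethoxyphenyl)prop-2-en-1-yl]oxy}dimethylsilane | C=C(C)[C@H](O[Si](C)(C)C(C)(C)C)CC/C(C)=C/COc1c(OC)cc(/C=C/CO[Si](C)(C)C(C)(C)C)cc1OC | intermediate
20 | (3R,6E)-8-{4-[(1E)-3-hydroxyprop-1-en-1-yl]-2,6-dimethoxyphenoxy}-2,6-dimethylocta-1,6-dien-3-ol | C=C(C)[C@H](O)CC/C(C)=C/COc1c(OC)cc(/C=C/CO)cc1OC | target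

**Totals:** 9 steps in all. The longest linear sequence is 7 steps (steps 1–4, 7, 8, 9).

**Steps most likely to fail**

Step 7 (alkenyl transfer to the aryl chloromethyl ether). The capture may be overtaken by several processes:
- alkyl transfer from aluminium
- self-alkylation of the electron-rich ring of the electrophile
- protodemetalation
- aluminium-induced cleavage of the new allyl aryl ether

Fallback with known chemistry: setting out from 9, the same methylalumination and ate formation are run up to 16. The alanate is then treated with paraformaldehyde (THF, 0 °C → rt) to give (2E,6R)-6-[(tert-butyldimethylsilyl)oxy]-3,7-dimethylocta-2,7-dien-1-ol F1. A Mitsunobu etherification of this primary allylic alcohol with phenol 10 (PPh3, diisopropyl azodicarboxylate, THF, 0 °C → rt) forms the C8–O bond instead of the C7–C8 bond. It comes back to the route at 17, and steps 5 and 6 then become unnecessary.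

Step 6 (chlorinolysis next to an activated arene). The ring positions ortho and para to the two methoxy groups may suffer chlorination or sulfenylation, and the chloride may hydrolyse on handling. Fallback: setting out from 10, the phenoxide is O-alkylated with a large excess of bromochloromethane (NaOH, THF, reflux), a method established for 2,6-disubstituted phenols. Bromide leaves selectively and the excess suppresses the diaryl formal. This uses no electrophilic chlorine or sulfur reagent and comes back to the route directly at 13. No compound outside the list is made (F0).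

Step 3 (facial selectivity). Isopropenyl and the unbranched alkynyl arm may be discriminated too poorly by the oxazaborolidine, leaving the single stereocentre with insufficient enantiopurity. Fallback: setting out from 7, Luche reduction (NaBH4, CeCl3·7H2O, MeOH, −78 °C) gives racemic 2-methylhept-1-en-6-yn-3-ol F2. A Sharpless kinetic resolution follows (Ti(OiPr)4, L-(+)-diisopropyl tartrate, t-BuOOH 0.6 equiv, 4 Å sieves, CH2Cl2, −20 °C). It consumes the (S)-enantiomer as the erythro epoxy alcohol (S)-1-[(R)-2-methyloxiran-2-yl]pent-4-yn-1-ol F3 and leaves the slow-reacting (R)-alcohol. After chromatography this comes back to the route at 8.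

**Further compounds**
F1 | step 7 | (2E,6R)-6-[(tert-butyldimethylsilyl)oxy]-3,7-dimethylocta-2,7-dien-1-ol | C=C(C)[C@H](O[Si](C)(C)C(C)(C)C)CC/C(C)=C/CO
F0 | step 6 | none | none
F2 | step 3 | rac-2-methylhept-1-en-6-yn-3-ol | C=C(C)C(O)CCC#C
F3 | step 3 | (S)-1-[(R)-2-methyloxiran-2-yl]pent-4-yn-1-ol | C[C@@]1(CO1)[C@@H](O)CCC#C
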